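At 25 min, when theta and eta are read, we ask how often each partner charge has turned over into product.

| setting | Saturday's | Wednesday's | theta | eta |
|---|---|---|---|---|
| starting material | 0.065 M | 0.065 M | 0.065 M | 0.065 M |
| coupling partner | 0.32 equiv | 0.55 equiv | 0.600 equiv | 0.900 equiv |
| remark | run made earlier | run made earlier |  |  |
| time |  |  | 25 min | 25 min |

- Saturday's (time / min: product / %): 2.00: 15.6; 6.00: 27.3; 12.0: 28.8; 20.0: 31.9; 25.0: 30.5
- Wednesday's (time / min: product / %): 2.00: 30.2; 4.00: 39.2; 8.00: 47.2; 12.0: 49.3; 25.0: 53.5

(readings scatter by 1 percentage point)

- a reading or a percentage of product counts all its forms, free or not

- the flask that ends with the higher amount of product, in percent of the starting material charged, or "neither" when 2 percentage points or less lies between them (theta / eta / neither)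
- final product, as a percentage of the starting material charged, in theta
- final product, as a percentage of the starting material charged, in eta

We build the flask up step by step. With the main step alone, one partner makes one product, and the partner is the limiting reagent in both flasks. The ceilings are therefore 60.0% for theta and 90.0% for eta.

Next we add the finite time. At the last reading, Saturday's run reads 0.953 of its partner charge as product and Wednesday's 0.973, which the scatter of 1 percentage point does not separate. Their mean, 0.963, lowers theta to 57.8% and eta to 86.7%.

Last we add the thinning of the starting material, taking the partner's loss per minute as proportional to the partner present and to the starting material present. On that assumption the mean turnover corresponds to 3.29 partner lifetimes, while the starting material, taken as the average of its start and end values, comes to 0.790 of its charge across the two runs. Dividing gives 4.17, the turnover count, meaning partner lifetimes in this time per unit of mean starting material.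

Theta's mean starting material is 0.711, so 5.15% of its partner stays and we expect 56.9%. Eta's mean is lower than theta's, at 0.567, so 9.41% stays and we expect 81.5%. Our choice is eta.

The forecast also says eta, with 57.5% for theta and 81% for eta, which differ from our two figures, noting that in eta “both reagents run low together”.

The flasks give 57.5% in theta and 83.2% in eta, so eta ends higher.

    crystals ⇌ product, rate k1*(cs1 - [product]) while solid is left; crystals form when [product] > cs1 (solubility = 11.0 mM, k = 0.00630 s⁻¹)
    starting material + coupling partner → product, rate k2*[starting material]*[coupling partner]^1.5 (k = 0.820 M⁻¹·⁵ s⁻¹)

These percentages include the crystals, 40.1% in theta and 65.5% in eta. The partner left, as a share of its own charge, stands at 4.09% in theta against our 5.15%, and at 7.51% in eta against our 9.41%. A neighbour of theta charged with 0.360 equiv of partner has a mean starting material of 0.827, so the same count leaves 3.18% of its partner and gives 34.9% product. That neighbour keeps 3.6% of its partner and ends with 34.7% product.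

The numbers in the tables come from a simulation on assumed constants; noise was put on by code.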